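## Structural features

The target 20 is a 2,2-dimethylindane: a benzene ring fused along C3a–C7a to a cyclopentane whose C2 carries two methyl groups. The benzene ring is pentasubstituted. Besides the two fusion carbons it bears an acetoxymethyl arm at C4, a 2-chloroethyl arm at C5 and a butanoyloxymethyl arm at C6, and C7–H is the only aromatic hydrogen. There is no stereocentre, so the problem is entirely one of regiochemistry and chemoselectivity. The fragile groups are two different benzylic esters, which must not be exchanged, hydrolysed or hydrogenolysed, and a primary alkyl chloride. That chloride sits next to the C4 oxygen arm, so a free C4 alkoxide could close a six-membered isochroman ether. The real difficulty is to place three different carbon substituents on the contiguous positions C4, C5 and C6 and to tell apart two nearly identical benzylic oxygens. The key step exploits this contiguity beside C7–H: an iodide at C5 whose C4 neighbour is already substituted has C6–H as its only ortho hydrogen, so a palladium/norbornene relay can functionalise only C6 and then C5. Because the C6 carbon enters as an ester while the C4 carbon is already a protected alcohol, the two oxygens are differentiated by construction. Atom-by-atom mapping of 8 and 13 onto 20 puts every arm on the correct ring carbon, so no structure needed correction.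

## Logic of the disconnections

**20 ⇒ 19 ⇒ 18.** The acyl–oxygen bond of the C4 acetate is cut last, and the C4 oxygen is traced back to a silyl ether. The acetate is the more labile of the two esters, so it should not meet hydride, borane or oxidant. The gain is that every earlier intermediate holds a single ester. The demand is a desilylation that leaves the butanoate alone and does not let the freed C4 hydroxyl displace the chloride of the neighbouring arm, which calls for buffered acidic fluoride and not a basic one.

**18 ⇒ 17 ⇒ 16 ⇒ 15.** The C–Cl bond and then the terminal C–O bond of the C5 side chain are cut back to a vinyl group. Vinyl is the two-carbon unit that the key step can deliver, and the alkyl chloride is kept out of all earlier steps. The demand is an anti-Markovnikov hydration that tolerates a benzylic ester, followed by a neutral chlorination.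

**15 ⇒ 14 ⇒ 13.** The acyl–oxygen bond of the butanoate is cut and the C6 hydroxymethyl carbon is returned to the ester oxidation level. At this stage the C4 oxygen is silylated and the C6 oxygen is the only free one, which solves the differentiation problem. The demand is a hydride reduction of a hindered aryl ester that spares the alkene and the silyl ether.

**13 ⇒ 8 + 11 + 12.** Two aryl–carbon bonds are cut in one operation: C6–carbonyl and C5–vinyl. This turns a ring with three contiguous carbon arms into a ring with one arm and one iodide plus two simple partners. The forward step must act at C6 only, act once, and must not couple 8 with 12 directly.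

**11 ⇒ 9 + 10.** The acyl–oxygen bond of the mixed anhydride is cut. Its hindered aroyl half is there only to direct reaction to the carbonate carbonyl.

**8 ⇒ 7 ⇒ 6 ⇒ 5.** The O–Si bond is cut, the C4 hydroxymethyl carbon is returned to a carboxylic acid, and the C5–I bond is removed. The carboxyl group is then both the future C4 arm and the directing group for C5 functionalisation. The demand is mono-iodination at the only free ortho position and a reduction that leaves the aryl iodide intact.

**5 ⇒ 4 ⇒ 3 ⇒ 2 ⇒ 1.** The C4–carboxyl bond is cut to an aryl bromide, the C1 methylene is returned to a ketone, and the two C2–methyl bonds are cut. The ketone of 1 makes C2 the only enolisable position. After its removal C1 and C3 are equivalent, so the bromine ends up unambiguously at C4. The demands are exhaustive C-methylation, a deoxygenation without skeletal rearrangement, and a clean halogen–lithium exchange.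

## Other disconnections considered

**Alternative 1:** The cut goes through the benzene ring at C7–C7a and C3a–C4. It leads to diene A2, whose C4=C5 alkene lies in a dihydropyran that holds the C4 and C5 oxygen arms as one cyclic ether, and to enone A3. Forward, a Lewis acid promoted [4+2] cycloaddition would give the cis-fused adduct A1 with every core carbon in place.
- In its favour: it is strongly convergent, and neither regiochemistry nor configuration matters. Removing the ketone makes C1 and C3 equivalent and aromatisation erases the stereocentres. On this point it is better than the chosen plan, which relies on site-selective C–H chemistry.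
- Against it here: after A1 the six-membered ring must be dehydrogenated beside an allylic and later benzylic butanoate, and the ketone must be removed. The cyclic ether must then be opened unsymmetrically to a benzylic acetate and a homobenzylic chloride. Acyl halide opening of an isochroman would be expected to break the benzylic C–O bond, which puts chloride and acetate the wrong way round. The allylic ester of A2 is also exposed to the Lewis acid.
- Comparison: structurally it builds the ring and then repairs oxidation levels, while the chosen plan keeps the arene and adds arms in their final positions. Mechanistically a concerted cycloaddition is at least as predictable as the three-component palladium relay. On step count it is probably shorter on paper, about nine to eleven operations, but two late steps have no inherent bias in the needed direction.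

**Alternative 2:** The cut is at C3a–C7a and C4–C5 and opens both rings to the acyclic enyne–ynoate A5. Forward, a thermal intramolecular dehydro-Diels–Alder reaction would give a strained cyclic allene that aromatises by moving hydrogen from C5 to C7, giving A4.
- In its favour: both rings and the whole substitution pattern form in one metal-free step, and the tether fixes the regiochemistry. A4 already carries the chloroethyl arm and two differently masked oxygens, so its end game is about two operations shorter. This is a clear advantage over the chosen plan.
- Against it here: A5 needs a quaternary carbon flanked by two propargylic methylenes, which are neopentyl positions closed to direct substitution. It also needs a desymmetrised diyne and a stereodefined trisubstituted enyne with an allylic silyl ether and a homoallylic chloride. Cyclisations of this type usually need high temperatures, at which the hydrogen shift may follow stepwise radical or ionic paths and the chloride may eliminate.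
- Comparison: structurally A4 is closer to 20 than 13 is. Mechanistically the thermal step is less controllable than a relay whose site selectivity is enforced by the substitution pattern. Step counts are expected to be similar once the assembly of A5 is included.

**Alternative 3:** The cut is at C6–C7 and C3a–C4 and leads to ketodiester A7 and formyl ketone A8. Forward, a base-mediated double condensation of the two active methylenes with the formyl carbon and the ring ketone, followed by dehydration, would give the hydroxyisophthalate A6.
- In its favour: it uses two cheap components and classical, robust chemistry. It reaches a fully substituted benzene ring with the C4 and C6 carbons at a useful oxidation level in far fewer steps than the chosen plan needs to reach 13. On both counts it is the better.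
- Against it here: the two methyl esters of A6 are almost equivalent. They differ only in that one neighbours the ring methylene at C3 and the other neighbours C7–H, yet 20 needs them as an acetate and a butanoate. The C5 phenol must also be converted to a carbon chain through a sulfonate flanked by two ortho esters.
- Comparison: the chosen plan brings the C4 and C6 carbons in at different times and oxidation levels, so their differentiation is automatic. Here it would rest on a small steric bias or on statistical mono-functionalisation. The short front end would be paid for by extra, poorly selective steps at the back, giving a similar overall length.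

Key step: step 8

Remark on numbering: the locants C1 to C7a follow one numbering of the indane throughout (C4 acetoxymethyl arm, C5 chloroethyl arm, C6 butanoyloxymethyl arm, C7–H), also where nomenclature rules would renumber an intermediate.

Remark on protecting group: the tert-butyldimethylsilyl ether is kept at C4 because it should survive Cs2CO3 at 100 °C, i-Bu2AlH, 9-borabicyclo[3.3.1]nonane, perborate and phosphonium chemistry, and it leaves under buffered acidic fluoride.

## Route

Step 1
Reactants: 1 4-bromo-1-indanone
Product: 2 4-bromo-2,2-dimethylindan-1-one
Conditions: NaH (2.5 equiv), MeI (3 equiv), THF, 0 °C → rt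
Reagents that add atoms: iodomethane, CI
Why: Exhaustive enolate C-alkylation; C2 is the only enolisable position of 1, so two deprotonation–methylation cycles should stop cleanly at the gem-dimethyl ketone.

Step 2
Reactants: 2 4-bromo-2,2-dimethylindan-1-one
Product: 3 4-bromo-2,2-dimethylindane
Conditions: Et3SiH (3 equiv), CF3CO2H, 60 °C
Reagents that add atoms: none
Why: Ionic hydrogenation of an aryl ketone; protonation, hydride transfer from silicon, ionisation at the benzylic carbon and a second hydride transfer should give the methylene, and the aryl bromide is inert to silane and acid.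

Step 3
Reactants: 3 4-bromo-2,2-dimethylindane
Product: 5 2,2-dimethylindane-4-carboxylic acid, via aryllithium 4 (not isolated)
Conditions: n-BuLi (1.1 equiv), THF, −78 °C; CO2 (g), −78 °C → rt; aq. HCl
Reagents that add atoms: n-butyllithium, [Li]CCCC (lithium of 4 only); carbon dioxide, O=C=O
Why: Bromine–lithium exchange at −78 °C is faster than benzylic deprotonation, and carboxylation of the aryllithium followed by acidification should give the acid.

Step 4
Reactants: 5 2,2-dimethylindane-4-carboxylic acid
Product: 6 5-iodo-2,2-dimethylindane-4-carboxylic acid
Conditions: Pd(OAc)2 (5 mol %), PhI(OAc)2 (0.75 equiv), I2 (0.75 equiv), DMF, 100 °C, dark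
Reagents that add atoms: iodine, II
Why: Carboxylate-directed ortho C–H iodination; the carboxylate binds divalent palladium, cyclopalladation can occur only at C5 because the other ortho position is the fusion carbon C3a, and IOAc formed in the flask converts the C–Pd bond to C–I. This catalytic protocol suits ortho-alkyl benzoic acids, where lithiation would tend to go to the benzylic position.

Step 5
Reactants: 6 5-iodo-2,2-dimethylindane-4-carboxylic acid
Product: 7 (5-iodo-2,2-dimethylindan-4-yl)methanol
Conditions: BH3·THF (2.5 equiv), THF, 0 °C → rt; MeOH quench
Reagents that add atoms: none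
Why: Borane reduces a free carboxylic acid through its acyloxyborane and leaves an aryl iodide alone, whereas LiAlH4 could cause hydrodeiodination.

Step 6
Reactants: 7 (5-iodo-2,2-dimethylindan-4-yl)methanol
Product: 8 tert-butyl[(5-iodo-2,2-dimethylindan-4-yl)methoxy]dimethylsilane
Conditions: TBSCl (1.2 equiv), imidazole (2.5 equiv), DMF, rt
Reagents that add atoms: tert-butyldimethylsilyl chloride, CC(C)(C)[Si](C)(C)Cl
Why: Standard imidazole-promoted silylation of a primary benzylic alcohol; the ether masks the C4 oxygen until the last two steps.

Step 7
Reactants: 9 2,4,6-trimethylbenzoic acid; 10 isopropyl chloroformate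
Product: 11 isopropyl carbonic 2,4,6-trimethylbenzoic anhydride
Conditions: Et3N (1.1 equiv), CH2Cl2, 0 °C
Reagents that add atoms: none
Why: Mixed carbonic–carboxylic anhydride formation by O-acylation of the ammonium carboxylate; the two ortho methyl groups slow disproportionation and later steer attack to the carbonate carbonyl.

Step 8
Reactants: 8 tert-butyl[(5-iodo-2,2-dimethylindan-4-yl)methoxy]dimethylsilane; 11 isopropyl carbonic 2,4,6-trimethylbenzoic anhydride; 12 vinylboronic acid pinacol ester
Product: 13 isopropyl 4-[(tert-butyldimethylsilyloxy)methyl]-5-ethenyl-2,2-dimethylindane-6-carboxylate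
Conditions: Pd(OAc)2 (10 mol %), tri(2-furyl)phosphine (25 mol %), norbornene (1 equiv), Cs2CO3 (3 equiv), 11 (2 equiv), 12 (2 equiv), 1,4-dioxane, 100 °C, argon
Reagents that add atoms: none
Why: Catellani reaction (palladium/norbornene relay) with ortho C–H alkoxycarbonylation and a Suzuki-type ipso ending. Zerovalent palladium inserts into the C5–I bond of 8, norbornene inserts into the aryl–palladium bond, and the alkylpalladium, which has no accessible syn β-hydrogen, palladates C6–H to give a five-membered aryl–norbornyl palladacycle of divalent palladium. The palladacycle takes up 11 at its carbonate carbonyl, the aroyl carbonyl being screened by two ortho methyl groups, and reductive elimination through tetravalent palladium forms the C6–CO2i-Pr bond. Now flanked at C4 and C6, the intermediate expels norbornene by β-carbon elimination, and the C5 arylpalladium species transmetalates with 12 and reductively eliminates to form the C5–vinyl bond and return zerovalent palladium. The closest known reactions are ortho alkoxycarbonylation of aryl iodides with carbonate anhydrides ended by Heck or hydride capture, and Catellani sequences ended by Suzuki coupling; this step merges the two. No ring is closed and no stereocentre is created. The step needs reaction at C6 only, a single ortho event and no direct coupling of 8 with 12; the C4 substituent secures the first two by leaving one ortho hydrogen and forcing norbornene out after one event, and the third rests on norbornene insertion outpacing transmetalation of a pinacol boronate under anhydrous carbonate.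

Step 9
Reactants: 13 isopropyl 4-[(tert-butyldimethylsilyloxy)methyl]-5-ethenyl-2,2-dimethylindane-6-carboxylate
Product: 14 {4-[(tert-butyldimethylsilyloxy)methyl]-5-ethenyl-2,2-dimethylindan-6-yl}methanol
Conditions: i-Bu2AlH (2.5 equiv), CH2Cl2, −78 → 0 °C; aq. KNaC4H4O6 (potassium sodium tartrate)
Reagents that add atoms: none
Why: Aluminium hydride reduction of the aryl ester to the benzylic alcohol; the alkene, the silyl ether and the arene are not touched.

Step 10
Reactants: 14 {4-[(tert-butyldimethylsilyloxy)methyl]-5-ethenyl-2,2-dimethylindan-6-yl}methanol
Product: 15 {4-[(tert-butyldimethylsilyloxy)methyl]-5-ethenyl-2,2-dimethylindan-6-yl}methyl butanoate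
Conditions: butanoyl chloride (1.2 equiv), pyridine, DMAP (cat.), CH2Cl2, 0 °C → rt
Reagents that add atoms: butanoyl chloride, CCCC(=O)Cl
Why: Nucleophile-catalysed O-acylation of the only free hydroxyl; the C4 oxygen is still silylated, so the butanoate can go only to the C6 arm.

Step 11
Reactants: 15 {4-[(tert-butyldimethylsilyloxy)methyl]-5-ethenyl-2,2-dimethylindan-6-yl}methyl butanoate
Product: 17 {4-[(tert-butyldimethylsilyloxy)methyl]-5-(2-hydroxyethyl)-2,2-dimethylindan-6-yl}methyl butanoate, via alkylborane 16 (not isolated)
Conditions: 9-borabicyclo[3.3.1]nonane (1.5 equiv), THF, 0 °C → rt; NaBO3·4H2O, H2O, rt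
Reagents that add atoms: 9-borabicyclo[3.3.1]nonane, [H]B1C2CCCC1CCC2 (boron unit of 16 only); sodium perborate tetrahydrate, [Na+].[Na+].O[B-]1(O)OO[B-](O)(O)OO1 (oxygen of 17; water of crystallisation omitted)
Why: Anti-Markovnikov hydroboration–oxidation; the bulky borane should add boron to the terminal carbon of the twisted, di-ortho-substituted styrene and ignore the ester at room temperature, and perborate oxidises the C–B bond at near-neutral pH so the benzylic butanoate is not saponified.

Step 12
Reactants: 17 {4-[(tert-butyldimethylsilyloxy)methyl]-5-(2-hydroxyethyl)-2,2-dimethylindan-6-yl}methyl butanoate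
Product: 18 {4-[(tert-butyldimethylsilyloxy)methyl]-5-(2-chloroethyl)-2,2-dimethylindan-6-yl}methyl butanoate
Conditions: PPh3 (1.3 equiv), CCl4 (3 equiv), CH2Cl2, rt → 40 °C
Reagents that add atoms: tetrachloromethane, ClC(Cl)(Cl)Cl
Why: Appel reaction; the alkoxyphosphonium ion of the primary alcohol is displaced by chloride under neutral conditions that should leave the ester and the silyl ether intact.

Step 13
Reactants: 18 {4-[(tert-butyldimethylsilyloxy)methyl]-5-(2-chloroethyl)-2,2-dimethylindan-6-yl}methyl butanoate
Product: 19 [5-(2-chloroethyl)-4-(hydroxymethyl)-2,2-dimethylindan-6-yl]methyl butanoate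
Conditions: HF·pyridine, pyridine, THF, 0 °C → rt
Reagents that add atoms: none
Why: Fluoride-mediated desilylation under buffered acidic conditions; the freed benzylic hydroxyl stays protonated, so it should neither displace the neighbouring chloride nor attack the butanoate.

Step 14
Reactants: 19 [5-(2-chloroethyl)-4-(hydroxymethyl)-2,2-dimethylindan-6-yl]methyl butanoate
Product: 20 [4-(acetoxymethyl)-5-(2-chloroethyl)-2,2-dimethylindan-6-yl]methyl butanoate
Conditions: Ac2O (1.5 equiv), pyridine, DMAP (cat.), CH2Cl2, 0 °C → rt
Reagents that add atoms: acetic anhydride, CC(=O)OC(C)=O
Why: DMAP-catalysed acetylation of the primary benzylic alcohol; acyl transfer is much faster than any intramolecular etherification, and the butanoate and chloride are spectators.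

## Compound list

1 | 4-bromo-1-indanone | O=C1CCc2c1cccc2Br | starting material
2 | 4-bromo-2,2-dimethylindan-1-one | O=C1c2cccc(Br)c2CC1(C)C | intermediate
3 | 4-bromo-2,2-dimethylindane | Brc1cccc2c1CC(C)(C)C2 | intermediate
4 | (2,2-dimethylindan-4-yl)lithium | [Li]c1cccc2c1CC(C)(C)C2 | intermediate (not isolated)
5 | 2,2-dimethylindane-4-carboxylic acid | OC(=O)c1cccc2c1CC(C)(C)C2 | intermediate
6 | 5-iodo-2,2-dimethylindane-4-carboxylic acid | OC(=O)c1c(I)ccc2c1CC(C)(C)C2 | intermediate
7 | (5-iodo-2,2-dimethylindan-4-yl)methanol | OCc1c(I)ccc2c1CC(C)(C)C2 | intermediate
8 | tert-butyl[(5-iodo-2,2-dimethylindan-4-yl)methoxy]dimethylsilane | CC(C)(C)[Si](C)(C)OCc1c(I)ccc2c1CC(C)(C)C2 | intermediate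
9 | 2,4,6-trimethylbenzoic acid | Cc1cc(C)c(C(=O)O)c(C)c1 | starting material
10 | isopropyl chloroformate | CC(C)OC(=O)Cl | starting material
11 | isopropyl carbonic 2,4,6-trimethylbenzoic anhydride | CC(C)OC(=O)OC(=O)c1c(C)cc(C)cc1C | intermediate
12 | vinylboronic acid pinacol ester | C=CB1OC(C)(C)C(C)(C)O1 | starting material
13 | isopropyl 4-[(tert-butyldimethylsilyloxy)methyl]-5-ethenyl-2,2-dimethylindane-6-carboxylate | C=Cc1c(C(=O)OC(C)C)cc2c(c1CO[Si](C)(C)C(C)(C)C)CC(C)(C)C2 | intermediate
14 | {4-[(tert-butyldimethylsilyloxy)methyl]-5-ethenyl-2,2-dimethylindan-6-yl}methanol | C=Cc1c(CO)cc2c(c1CO[Si](C)(C)C(C)(C)C)CC(C)(C)C2 | intermediate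
15 | {4-[(tert-butyldimethylsilyloxy)methyl]-5-ethenyl-2,2-dimethylindan-6-yl}methyl butanoate | C=Cc1c(COC(=O)CCC)cc2c(c1CO[Si](C)(C)C(C)(C)C)CC(C)(C)C2 | intermediate
16 | {5-[2-(9-borabicyclo[3.3.1]nonan-9-yl)ethyl]-4-[(tert-butyldimethylsilyloxy)methyl]-2,2-dimethylindan-6-yl}methyl butanoate | CCCC(=O)OCc1cc2c(c(CO[Si](C)(C)C(C)(C)C)c1CCB1C3CCCC1CCC3)CC(C)(C)C2 | intermediate (not isolated)
17 | {4-[(tert-butyldimethylsilyloxy)methyl]-5-(2-hydroxyethyl)-2,2-dimethylindan-6-yl}methyl butanoate | CCCC(=O)OCc1cc2c(c(CO[Si](C)(C)C(C)(C)C)c1CCO)CC(C)(C)C2 | intermediate
18 | {4-[(tert-butyldimethylsilyloxy)methyl]-5-(2-chloroethyl)-2,2-dimethylindan-6-yl}methyl butanoate | CCCC(=O)OCc1cc2c(c(CO[Si](C)(C)C(C)(C)C)c1CCCl)CC(C)(C)C2 | intermediate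
19 | [5-(2-chloroethyl)-4-(hydroxymethyl)-2,2-dimethylindan-6-yl]methyl butanoate | CCCC(=O)OCc1cc2c(c(CO)c1CCCl)CC(C)(C)C2 | intermediate
20 | [4-(acetoxymethyl)-5-(2-chloroethyl)-2,2-dimethylindan-6-yl]methyl butanoate | CCCC(=O)OCc1cc2c(c(COC(C)=O)c1CCCl)CC(C)(C)C2 | target

## Step count and least certain steps

Total step count: 14. Longest linear sequence: 13 (steps 1 to 6 and 8 to 14); step 7 prepares reagent 11 in a side branch.

**Step 8 (key step).**
- Most likely failure: the C5 arylpalladium species couples with 12 before norbornene insertion and C–H palladation, or 12 inserts in Heck fashion instead of transmetalating, or 11 is consumed by the base. The Suzuki ending has to run under the anhydrous conditions that the anhydride needs, and this pairing of electrophile and terminating reagent is untested.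
- Fallback, setting out from 8 and 11 and returning at 13: run the same ortho alkoxycarbonylation with the established Heck ending, using tert-butyl acrylate (Pd(OAc)2, tri(2-furyl)phosphine, norbornene, Cs2CO3, toluene, 100 °C). This should give isopropyl 5-[(E)-3-tert-butoxy-3-oxoprop-1-enyl]-4-[(tert-butyldimethylsilyloxy)methyl]-2,2-dimethylindane-6-carboxylate F1. Ozonolysis with reductive work-up (O3, CH2Cl2/MeOH, −78 °C; Me2S) should cleave the alkene to isopropyl 4-[(tert-butyldimethylsilyloxy)methyl]-5-formyl-2,2-dimethylindane-6-carboxylate F2. Wittig methylenation (Ph3PCH3Br, KOt-Bu, THF, 0 °C) then leads back to 13.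

**Step 4.**
- Most likely failure: iodination of the electron-rich trialkylarene at C7 or C6 by IOAc outside the palladium cycle, or slow turnover because the hindered iodo acid holds on to the catalyst.
- Fallback, setting out from 5 and returning at 7 (replacing steps 4 and 5): (COCl)2 with catalytic DMF should give 2,2-dimethylindane-4-carbonyl chloride F3, and Et2NH then gives N,N-diethyl-2,2-dimethylindane-4-carboxamide F4. Kinetic directed ortho-metalation (s-BuLi, TMEDA, THF, −78 °C) should give N,N-diethyl-5-lithio-2,2-dimethylindane-4-carboxamide F5, because ring lithiation beside the amide is favoured under these conditions over deprotonation of the secondary C3 methylene. An iodine quench gives N,N-diethyl-5-iodo-2,2-dimethylindane-4-carboxamide F6. Cp2Zr(H)Cl in THF should reduce the hindered amide to 5-iodo-2,2-dimethylindane-4-carbaldehyde F7 without touching the iodide, and NaBH4 in MeOH gives 7.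

**Step 2.**
- Most likely failure: 1,2-methyl migration in the benzylic cation next to the quaternary carbon, or stalling at the alcohol stage because the bromo-substituted ring disfavours ionisation.
- Fallback, setting out from 2 and returning at 3: Wolff–Kishner reduction in the Huang-Minlon manner (N2H4·H2O, KOH, diethylene glycol, 130 → 200 °C), which passes through (4-bromo-2,2-dimethylindan-1-ylidene)hydrazine F8 (C=N geometry immaterial) and involves no cation.

**Step 13.**
- Most likely failure: intramolecular O-alkylation of the liberated C4 hydroxyl by the adjacent 2-chloroethyl arm to close an isochroman ring, or acid-promoted benzylic ionisation with loss or exchange of the ester.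
- Fallback, setting out from 15 and returning at 20 (replacing steps 11 to 14), which reorders the end game so that a free C4 hydroxyl never coexists with the chloride: desilylation of 15 (HF·pyridine, THF) should give [5-ethenyl-4-(hydroxymethyl)-2,2-dimethylindan-6-yl]methyl butanoate F9. Acetylation (Ac2O, pyridine, DMAP) gives [4-(acetoxymethyl)-5-ethenyl-2,2-dimethylindan-6-yl]methyl butanoate F10. Hydroboration with 9-borabicyclo[3.3.1]nonane gives {4-(acetoxymethyl)-5-[2-(9-borabicyclo[3.3.1]nonan-9-yl)ethyl]-2,2-dimethylindan-6-yl}methyl butanoate F11, and perborate oxidation gives [4-(acetoxymethyl)-5-(2-hydroxyethyl)-2,2-dimethylindan-6-yl]methyl butanoate F12. Appel chlorination (PPh3, CCl4) then gives 20.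

## Further compounds

F1 | step 8 | isopropyl 5-[(E)-3-tert-butoxy-3-oxoprop-1-enyl]-4-[(tert-butyldimethylsilyloxy)methyl]-2,2-dimethylindane-6-carboxylate | CC(C)OC(=O)c1cc2c(c(CO[Si](C)(C)C(C)(C)C)c1/C=C/C(=O)OC(C)(C)C)CC(C)(C)C2
F2 | step 8 | isopropyl 4-[(tert-butyldimethylsilyloxy)methyl]-5-formyl-2,2-dimethylindane-6-carboxylate | CC(C)OC(=O)c1cc2c(c(CO[Si](C)(C)C(C)(C)C)c1C=O)CC(C)(C)C2
F3 | step 4 | 2,2-dimethylindane-4-carbonyl chloride | O=C(Cl)c1cccc2c1CC(C)(C)C2
F4 | step 4 | N,N-diethyl-2,2-dimethylindane-4-carboxamide | CCN(CC)C(=O)c1cccc2c1CC(C)(C)C2
F5 | step 4 | N,N-diethyl-5-lithio-2,2-dimethylindane-4-carboxamide | CCN(CC)C(=O)c1c([Li])ccc2c1CC(C)(C)C2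
F6 | step 4 | N,N-diethyl-5-iodo-2,2-dimethylindane-4-carboxamide | CCN(CC)C(=O)c1c(I)ccc2c1CC(C)(C)C2
F7 | step 4 | 5-iodo-2,2-dimethylindane-4-carbaldehyde | O=Cc1c(I)ccc2c1CC(C)(C)C2
F8 | step 2 | (4-bromo-2,2-dimethylindan-1-ylidene)hydrazine, C=N geometry not defined | NN=C1c2cccc(Br)c2CC1(C)C
F9 | step 13 | [5-ethenyl-4-(hydroxymethyl)-2,2-dimethylindan-6-yl]methyl butanoate | C=Cc1c(COC(=O)CCC)cc2c(c1CO)CC(C)(C)C2
F10 | step 13 | [4-(acetoxymethyl)-5-ethenyl-2,2-dimethylindan-6-yl]methyl butanoate | C=Cc1c(COC(=O)CCC)cc2c(c1COC(C)=O)CC(C)(C)C2
F11 | step 13 | {4-(acetoxymethyl)-5-[2-(9-borabicyclo[3.3.1]nonan-9-yl)ethyl]-2,2-dimethylindan-6-yl}methyl butanoate | CCCC(=O)OCc1cc2c(c(COC(C)=O)c1CCB1C3CCCC1CCC3)CC(C)(C)C2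
F12 | step 13 | [4-(acetoxymethyl)-5-(2-hydroxyethyl)-2,2-dimethylindan-6-yl]methyl butanoate | CCCC(=O)OCc1cc2c(c(COC(C)=O)c1CCO)CC(C)(C)C2
A1 | alternative 1 | racemic cis-fused Diels–Alder adduct, a cyclopenta[h]isochromenone with the butanoyloxymethyl group on the ring alkene and the ketone next to the gem-dimethyl carbon, relative configuration as in the SMILES | O=C1C(C)(C)C[C@@H]2CC(COC(=O)CCC)=C3CCOC[C@@H]3[C@H]12
A2 | alternative 1 | 2-(3,6-dihydro-2H-pyran-4-yl)prop-2-en-1-yl butanoate | C=C(COC(=O)CCC)C1=CCOCC1
A3 | alternative 1 | 5,5-dimethylcyclopent-2-en-1-one | O=C1C=CCC1(C)C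
A4 | alternative 2 | methyl 5-(2-chloroethyl)-6-[(tert-butyldimethylsilyloxy)methyl]-2,2-dimethylindane-4-carboxylate | COC(=O)c1c2CC(C)(C)Cc2cc(CO[Si](C)(C)C(C)(C)C)c1CCCl
A5 | alternative 2 | methyl (Z)-12-chloro-9-[(tert-butyldimethylsilyloxy)methyl]-5,5-dimethyldodec-9-ene-2,7-diynoate | COC(=O)C#CCC(C)(C)CC#C/C(CO[Si](C)(C)C(C)(C)C)=C/CCCl
A6 | alternative 3 | dimethyl 5-hydroxy-2,2-dimethylindane-4,6-dicarboxylate | COC(=O)c1cc2c(c(C(=O)OC)c1O)CC(C)(C)C2
A7 | alternative 3 | dimethyl 3-oxopentanedioate | COC(=O)CC(=O)CC(=O)OC
A8 | alternative 3 | 4,4-dimethyl-2-oxocyclopentane-1-carbaldehyde, racemic and enolisable | O=CC1CC(C)(C)CC1=O
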